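**Plan**
Retrosynthesis cuts, in order: the three O–CH3 bonds and the two ring–CHO bonds (from ArBr); C4–CH3 (Grignard on a 15-nor 4-ketone); C1'–CH2 of the isobutyl group and C1'–C1 (both made in one pot from an aryl acetal); then ring B at C6–C7 (ene reaction) and C10–C9 (conjugate addition).
Forward: ring A is 3-methylcyclohexenone; asymmetric conjugate addition builds quaternary C10, α-methylenation and a Lewis acid ene closure form ring B with the C7 isopropenyl group, then C11 hydration, C2=C3 dehydrogenation and silyl dienol ether formation.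
The union rests on two features: in ring A, C1 is the γ-carbon of the C4 ketone and sits next to quaternary C10, so the dienol ether C1=C2–C3=C4–OSi is nucleophilic at C1 on the face opposite the axial C10 methyl; on the arene, the benzylic carbon is ortho/para to three ring oxygens, so an acetal there can be ionised twice.
Key step: the aryl methoxycarbenium ion is captured at C1 (C1'–C1 bond), the benzylic methyl ether so formed is ionised again and the cation is allylated with a methallylsilane; hydrogenation, MeMgBr addition at C4, Br→CHO exchange and O-demethylation finish the route.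
Stereochemistry: C10 from the chiral copper catalyst; C7 from the chair-like ene transition state and C5 by equilibration to the trans-decalone; C1 anti to the C10 methyl; C1' by 1,3-allylic strain in the benzylic cation; C4 by equatorial Grignard attack.

Key step: step 9

Remark: eudesmane numbering is used (C10 bears the angular methyl, C5 is the ring-fusion CH, C1' is the benzylic carbon), and the enantiomeric purity delivered by step 1 is assumed to be raised, where needed, by crystallisation of a later intermediate.

Step 1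
Reactants: 1 3-methylcyclohex-2-en-1-one; 2 5-bromo-2-methylpent-2-ene
Product: 5 (3S)-2-[(dimethylamino)methyl]-3-methyl-3-(4-methylpent-3-en-1-yl)cyclohexan-1-one as a mixture of C2 epimers, via Grignard reagent 3 (not isolated), via magnesium enolate 4 (not isolated)
Conditions: 2, Mg, Et2O, reflux; then 1, Cu(OTf)2 (3 mol%), chiral C2-symmetric imidazolinium chloride (carbene precursor, 4 mol%, enantiomer giving 3S), Et2O, 0 °C; then CH2=NMe2+ I−, THF, −40 → 0 °C
Reagents that add atoms: dimethyl(methylidene)ammonium iodide (C=[N+](C)C.[I-])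
Why: Copper-catalysed asymmetric conjugate addition of the Grignard reagent to the β-methyl enone creates quaternary C10 with its configuration fixed by the chiral carbene ligand, and the regiodefined magnesium enolate between C4 and C5 is aminomethylated in a Mannich reaction, so C6 is attached exactly where ring B must close.

Step 2
Reactants: 5 Mannich base
Product: 7 (3S)-3-methyl-2-methylidene-3-(4-methylpent-3-en-1-yl)cyclohexan-1-one, via ammonium iodide 6 (not isolated)
Conditions: MeI, Et2O, rt; then NaHCO3 (aqueous), CH2Cl2, rt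
Reagents that add atoms: none
Why: Quaternisation of the Mannich base and E1cB loss of trimethylamine (standard α-methylenation) unveil the C5=C6 enone acceptor, and the stray C5 stereocentre of 5 disappears.

Step 3
Reactants: 7 α-methylene ketone
Product: 8 (4aS,7S,8aS)-4a-methyl-7-(prop-1-en-2-yl)octahydronaphthalen-1(2H)-one (trans-fused 15-noreudesm-11-en-4-one)
Conditions: Me2AlCl (1.2 equiv), CH2Cl2, −78 → 0 °C; then NaOMe (catalytic), MeOH, rt
Reagents that add atoms: none
Why: Lewis acid-promoted intramolecular ene reaction (cation–olefin addition to the s-cis α-methylene ketone, then proton transfer from a C11 methyl) closes ring B by the C6–C7 bond through a chair-like transition state in which ring A holds the C10 methyl axial and the forming isopropenyl group is equatorial, which sets C7 cis to the C10 methyl, and methoxide then equilibrates C5 to the trans-fused decalone.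

Step 4
Reactants: 8 isopropenyl ketone
Product: 9 (4aS,7S,8aS)-7-(2-hydroxypropan-2-yl)-4a-methyloctahydronaphthalen-1(2H)-one
Conditions: Co(acac)2 (20 mol%), PhSiH3, O2 (1 atm), THF, rt
Reagents that add atoms: dioxygen (O=O)
Why: Mukaiyama hydration (hydrogen-atom transfer from the Co(acac)2/PhSiH3 system, then oxygen trapping) hydrates the 1,1-disubstituted alkene with Markovnikov selectivity to the C11 tertiary alcohol without touching the ketone or any stereocentre.

Step 5
Reactants: 9 hydroxy ketone
Product: 12 (4aR,7S,8aS)-4a-methyl-7-[2-(triethylsilyloxy)propan-2-yl]-4a,5,6,7,8,8a-hexahydronaphthalen-1(4H)-one, via dilithium enolate 10 (not isolated), via bis-silyl enol ether 11 (not isolated)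
Conditions: LiN(i-Pr)2 (2.3 equiv), THF, −78 °C; Et3SiCl (2.6 equiv), HMPA, −78 °C → rt; then Pd(OAc)2 (10 mol%), O2 (1 atm), DMSO, 50 °C
Reagents that add atoms: chlorotriethylsilane (CC[Si](Cl)(CC)CC)
Why: Saegusa–Ito oxidation, in which the bulky amide removes the unhindered C3 methylene proton and not the ring-fusion C5–H, both oxygens are silylated and palladium-mediated dehydrosilylation gives the C2=C3 enone while C5 keeps its trans configuration.

Step 6
Reactants: 12 enone
Product: 13 triethyl{[(4aR,7S,8aS)-4a-methyl-7-[2-(triethylsilyloxy)propan-2-yl]-4a,5,6,7,8,8a-hexahydronaphthalen-1-yl]oxy}silane (ring A 1-silyloxy-1,3-diene)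
Conditions: Et3SiOTf (1.3 equiv), Et3N (3 equiv), CH2Cl2, 0 °C → rt
Reagents that add atoms: triethylsilyl trifluoromethanesulfonate (CC[Si](CC)(CC)OS(=O)(=O)C(F)(F)F)
Why: Soft enolisation under equilibrating silyl triflate/amine conditions should give the linearly conjugated dienol ether by loss of the allylic C1 proton (the extended isomer is the thermodynamic one and the competing C5–H is tertiary and at the ring fusion), which makes C1 the nucleophilic γ-terminus.

Step 7
Reactants: 14 2,4,6-trimethoxybenzaldehyde
Product: 15 3,5-dibromo-2,4,6-trimethoxybenzaldehyde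
Conditions: NBS (2.2 equiv), MeCN, rt
Reagents that add atoms: N-bromosuccinimide (O=C1CCC(=O)N1Br)
Why: Electrophilic aromatic bromination at the two open ring positions, each flanked by two methoxy groups, installs bromines that block arene alkylation in the key step and serve as latent formyl groups.

Step 8
Reactants: 15 dibromo aldehyde
Product: 16 1,3-dibromo-5-(dimethoxymethyl)-2,4,6-trimethoxybenzene
Conditions: HC(OMe)3, TsOH (5 mol%), MeOH, 50 °C
Reagents that add atoms: trimethyl orthoformate (COC(OC)OC)
Why: Acid-catalysed acetalisation with the orthoformate as water scavenger turns the hindered aldehyde into the precursor of the aryl-stabilised methoxycarbenium ion.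

Step 9
Reactants: 13 silyl dienol ether; 16 aryl dimethyl acetal
Product: 19 (1S,5S,7S,10R)-1-[(1S)-1-(3,5-dibromo-2,4,6-trimethoxyphenyl)-3-methylbut-3-en-1-yl]-11-(triethylsilyloxy)-15-noreudesm-2-en-4-one, via methyl ether 17 (not isolated), via benzylic cation 18 (not isolated)
Conditions: Me3SiOTf (0.1 equiv), CH2Cl2, −78 °C; then (2-methylallyl)trimethylsilane (3 equiv), Me3SiOTf (0.3 equiv), −78 → −40 °C; Et3N quench
Reagents that add atoms: (2-methylallyl)trimethylsilane (CC(=C)C[Si](C)(C)C)
Why: Catalytic Me3SiOTf ionises acetal 16 to the aryl-stabilised methoxycarbenium ion, which is attacked by C1, the γ-terminus of dienol ether 13 (vinylogous Mukaiyama addition), to give enone methyl ether 17; more Me3SiOTf then ionises the C1'–OMe bond and cation 18 is captured by the 2-methylallylsilane in a Hosomi–Sakurai-type SN1 allylation. The closest known reaction types are the vinylogous Mukaiyama addition of cyclic silyl dienol ethers to aryl acetals or benzylic cations and the diastereoselective SN1 allylation of α-branched electron-rich benzylic ethers. No ring is closed, since both bond formations are intermolecular. C1 is set in the first event: the cation approaches the ring A diene on the face opposite the axial C10 methyl, so the new C1–C1' bond is axial and trans to that methyl. C1' is set in the second event: 1,3-allylic strain with the ortho-methoxy groups holds the C1–H bond in the plane of cation 18, C2 and C10 then flank its two faces, and the allylsilane enters past the sp2 C2–H and anti to quaternary C10, which gives the S configuration. The step needs γ- over α-attack (C3 is shielded by the silyloxy-bearing C4 and carries the smaller coefficient), a single addition of 13 (catalytic acid at −78 °C, where 17 should not yet ionise) and no arene alkylation (the two ring bromines block the open positions).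

Step 10
Reactants: 19 methallyl enone
Product: 20 (1S,5S,7S,10R)-1-[(1S)-1-(3,5-dibromo-2,4,6-trimethoxyphenyl)-3-methylbutyl]-11-(triethylsilyloxy)-15-noreudesman-4-one
Conditions: H2 (4 atm), 5% Rh/Al2O3, EtOAc, rt
Reagents that add atoms: none
Why: Heterogeneous hydrogenation over rhodium saturates the C2=C3 enone bond and the 2-methylallyl group (giving the isobutyl chain) while sparing the aryl bromides, creates no stereocentre, and its neutral conditions leave the epimerisable C5 untouched.

Step 11
Reactants: 20 saturated ketone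
Product: 21 (1S,4R,5S,7S,10R)-1-[(1S)-1-(3,5-dibromo-2,4,6-trimethoxyphenyl)-3-methylbutyl]-11-(triethylsilyloxy)eudesman-4-ol
Conditions: MeMgBr (3 equiv), CeCl3 (3 equiv), THF, −78 °C; NH4Cl (aqueous)
Reagents that add atoms: methylmagnesium bromide (C[Mg]Br)
Why: Grignard addition with CeCl3 (which suppresses enolisation of C5–H): axial attack on the C4 ketone is blocked by the 1,3-diaxial C10 methyl, so the methyl group enters equatorially and the hydroxyl ends up axial and cis to the C10 methyl, as in the target.

Step 12
Reactants: 21 dibromo carbinol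
Product: 23 2,4,6-trimethoxy-5-{(1S)-1-[(1S,4R,5S,7S,10R)-4,11-dihydroxyeudesman-1-yl]-3-methylbutyl}benzene-1,3-dicarbaldehyde, via aryldilithium 22 (not isolated)
Conditions: t-BuLi (6 equiv), THF, −78 °C; DMF, −78 → 0 °C; then 1 M HCl, THF, rt
Reagents that add atoms: N,N-dimethylformamide (CN(C)C=O)
Why: Double bromine–lithium exchange (each aryllithium is flanked by two chelating methoxy groups) and formylation with DMF (Bouveault-type) install both aldehydes, and the acidic hydrolysis also cleaves the tertiary triethylsilyl ether.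

Step 13
Reactants: 23 tri-O-methyl dialdehyde
Product: 24 2,4,6-trihydroxy-5-{(1S)-1-[(1S,4R,5S,7S,10R)-4,11-dihydroxyeudesman-1-yl]-3-methylbutyl}benzene-1,3-dicarbaldehyde (target)
Conditions: NaSEt (10 equiv), DMF, 110 °C; then 1 M HCl, 0 °C
Reagents that add atoms: none
Why: Nucleophilic demethylation (SN2 attack of thiolate on the three methyl groups, each ortho to a formyl group that stabilises the phenoxide leaving group) frees the phloroglucinol under basic conditions that leave both tertiary alcohols intact.

**Compound list**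
1 | 3-methylcyclohex-2-en-1-one | CC1=CC(=O)CCC1 | starting material
2 | 5-bromo-2-methylpent-2-ene | CC(C)=CCCBr | starting material
3 | (4-methylpent-3-en-1-yl)magnesium bromide | CC(C)=CCC[Mg]Br | intermediate
4 | bromomagnesium (3S)-3-methyl-3-(4-methylpent-3-en-1-yl)cyclohex-1-en-1-olate | Br[Mg]OC1=C[C@](C)(CCC=C(C)C)CCC1 | intermediate
5 | (3S)-2-[(dimethylamino)methyl]-3-methyl-3-(4-methylpent-3-en-1-yl)cyclohexan-1-one (C2 epimers) | CN(C)CC1C(=O)CCC[C@@]1(C)CCC=C(C)C | intermediate
6 | N-methyl quaternary ammonium iodide of 5 | C[N+](C)(C)CC1C(=O)CCC[C@@]1(C)CCC=C(C)C.[I-] | intermediate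
7 | (3S)-3-methyl-2-methylidene-3-(4-methylpent-3-en-1-yl)cyclohexan-1-one | C=C1C(=O)CCC[C@@]1(C)CCC=C(C)C | intermediate
8 | (4aS,7S,8aS)-4a-methyl-7-(prop-1-en-2-yl)octahydronaphthalen-1(2H)-one | C1CCC(=O)[C@H]2C[C@@H](C(C)=C)CC[C@]12C | intermediate
9 | (4aS,7S,8aS)-7-(2-hydroxypropan-2-yl)-4a-methyloctahydronaphthalen-1(2H)-one | C1CCC(=O)[C@H]2C[C@@H](C(C)(C)O)CC[C@]12C | intermediate
10 | dilithium C3=C4 enolate and C11 alkoxide of 9 | C1CC=C(O[Li])[C@H]2C[C@@H](C(C)(C)O[Li])CC[C@]12C | intermediate
11 | bis(triethylsilyl) derivative of 9 (C3=C4 silyl enol ether, C11 silyl ether) | C1CC=C(O[Si](CC)(CC)CC)[C@H]2C[C@@H](C(C)(C)O[Si](CC)(CC)CC)CC[C@]12C | intermediate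
12 | (4aR,7S,8aS)-4a-methyl-7-[2-(triethylsilyloxy)propan-2-yl]-4a,5,6,7,8,8a-hexahydronaphthalen-1(4H)-one | C1C=CC(=O)[C@H]2C[C@@H](C(C)(C)O[Si](CC)(CC)CC)CC[C@]12C | intermediate
13 | triethyl{[(4aR,7S,8aS)-4a-methyl-7-[2-(triethylsilyloxy)propan-2-yl]-4a,5,6,7,8,8a-hexahydronaphthalen-1-yl]oxy}silane | C1=CC=C(O[Si](CC)(CC)CC)[C@H]2C[C@@H](C(C)(C)O[Si](CC)(CC)CC)CC[C@]12C | intermediate
14 | 2,4,6-trimethoxybenzaldehyde | COc1cc(OC)c(C=O)c(OC)c1 | starting material
15 | 3,5-dibromo-2,4,6-trimethoxybenzaldehyde | COc1c(Br)c(OC)c(C=O)c(OC)c1Br | intermediate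
16 | 1,3-dibromo-5-(dimethoxymethyl)-2,4,6-trimethoxybenzene | COC(OC)c1c(OC)c(Br)c(OC)c(Br)c1OC | intermediate
17 | (1R,5S,7S,10R)-1-[(3,5-dibromo-2,4,6-trimethoxyphenyl)(methoxy)methyl]-11-(triethylsilyloxy)-15-noreudesm-2-en-4-one (C1' epimers) | COC(c1c(OC)c(Br)c(OC)c(Br)c1OC)[C@@H]1C=CC(=O)[C@H]2C[C@@H](C(C)(C)O[Si](CC)(CC)CC)CC[C@]12C | intermediate
18 | benzylic cation from 17 (triflate salt) | [CH+](c1c(OC)c(Br)c(OC)c(Br)c1OC)[C@@H]1C=CC(=O)[C@H]2C[C@@H](C(C)(C)O[Si](CC)(CC)CC)CC[C@]12C.[O-]S(=O)(=O)C(F)(F)F | intermediate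
19 | (1S,5S,7S,10R)-1-[(1S)-1-(3,5-dibromo-2,4,6-trimethoxyphenyl)-3-methylbut-3-en-1-yl]-11-(triethylsilyloxy)-15-noreudesm-2-en-4-one | CC(=C)C[C@H](c1c(OC)c(Br)c(OC)c(Br)c1OC)[C@@H]1C=CC(=O)[C@H]2C[C@@H](C(C)(C)O[Si](CC)(CC)CC)CC[C@]12C | intermediate
20 | (1S,5S,7S,10R)-1-[(1S)-1-(3,5-dibromo-2,4,6-trimethoxyphenyl)-3-methylbutyl]-11-(triethylsilyloxy)-15-noreudesman-4-one | CC(C)C[C@H](c1c(OC)c(Br)c(OC)c(Br)c1OC)[C@@H]1CCC(=O)[C@H]2C[C@@H](C(C)(C)O[Si](CC)(CC)CC)CC[C@]12C | intermediate
21 | (1S,4R,5S,7S,10R)-1-[(1S)-1-(3,5-dibromo-2,4,6-trimethoxyphenyl)-3-methylbutyl]-11-(triethylsilyloxy)eudesman-4-ol | CC(C)C[C@H](c1c(OC)c(Br)c(OC)c(Br)c1OC)[C@@H]1CC[C@@](C)(O)[C@H]2C[C@@H](C(C)(C)O[Si](CC)(CC)CC)CC[C@]12C | intermediate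
22 | 3,5-dilithio analogue of 21 as its lithium C4 alkoxide | CC(C)C[C@H](c1c(OC)c([Li])c(OC)c([Li])c1OC)[C@@H]1CC[C@@](C)(O[Li])[C@H]2C[C@@H](C(C)(C)O[Si](CC)(CC)CC)CC[C@]12C | intermediate
23 | 2,4,6-trimethoxy-5-{(1S)-1-[(1S,4R,5S,7S,10R)-4,11-dihydroxyeudesman-1-yl]-3-methylbutyl}benzene-1,3-dicarbaldehyde | CC(C)C[C@H](c1c(OC)c(C=O)c(OC)c(C=O)c1OC)[C@@H]1CC[C@@](C)(O)[C@H]2C[C@@H](C(C)(C)O)CC[C@]12C | intermediate
24 | 2,4,6-trihydroxy-5-{(1S)-1-[(1S,4R,5S,7S,10R)-4,11-dihydroxyeudesman-1-yl]-3-methylbutyl}benzene-1,3-dicarbaldehyde | CC(C)C[C@H](c1c(O)c(C=O)c(O)c(C=O)c1O)[C@@H]1CC[C@@](C)(O)[C@H]2C[C@@H](C(C)(C)O)CC[C@]12C | target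

**Step count**
Total: 13 steps. Longest linear sequence: 11 steps (steps 1–6 and 9–13); steps 7–8 form the two-step aryl branch.

**Steps most likely to fail**

1. Step 9 (key step). Cation 18 may lose the C1 proton (E1) to an aryl-conjugated dienone, which would erase C1. A second molecule of 13 may add to 18, or attack may occur at C3 (α) and not at C1 (γ). Fallback, setting out from 15 and 13 and returning at 20: the isobutyl group is carried in the electrophile, so that no cation is formed next to C1–H. Addition of isobutylmagnesium bromide to 15 gives 1-(3,5-dibromo-2,4,6-trimethoxyphenyl)-3-methylbutan-1-ol F1. Acetylation (Ac2O, DMAP, Et3N) gives the acetate F2. Me3SiOTf-catalysed SN1 coupling of F2 with 13 at −78 °C gives the isobutyl enone F3, which is hydrogenated under the conditions of step 10 to 20. In this variant C1' rests only on simple diastereoselection in an open transition state, so the C1' epimer is expected as a by-product and would be removed by chromatography.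

2. Step 3. The zwitterion formed after C6–C7 bonding may collapse to a cyclobutane (C5–C11 bond), the alkene may attack the ketone carbon C4 (carbonyl-ene), or C7 may form with low selectivity. Fallback, setting out from magnesium enolate 4 of step 1 and returning at 8: an oxocarbenium–olefin (Prins) closure replaces the ene reaction. Enolate 4 is trapped with dimethoxycarbenium tetrafluoroborate (from HC(OMe)3 and BF3·OEt2) to give the β-keto acetal F4. SnCl4 at −78 °C closes ring B to the 6-methoxy decalone F5 (chair-like transition state, isopropenyl equatorial). DBU eliminates methanol to the C5=C6 enone F6. Li in liquid NH3 then reduces the enone to the trans-fused ketone 8 without touching the isopropenyl group.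

3. Step 6. Deprotonation at the ring-fusion C5–H would give the cross-conjugated dienol ether, which would later react at C5 and could scramble the ring fusion. Fallback, setting out from 12 and returning at 13: thermodynamic enol acetylation (isopropenyl acetate, TsOH, reflux) gives the linearly conjugated dienyl acetate F7. Cleavage of the acetate with MeLi (2 equiv) generates the lithium dienolate regiospecifically, and Et3SiCl traps it on oxygen to give 13.

**Further compounds**
F1 | step 9 | 1-(3,5-dibromo-2,4,6-trimethoxyphenyl)-3-methylbutan-1-ol (racemic) | CC(C)CC(O)c1c(OC)c(Br)c(OC)c(Br)c1OC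
F2 | step 9 | 1-(3,5-dibromo-2,4,6-trimethoxyphenyl)-3-methylbutyl acetate (racemic) | CC(C)CC(OC(C)=O)c1c(OC)c(Br)c(OC)c(Br)c1OC
F3 | step 9 | (1S,5S,7S,10R)-1-[(1S)-1-(3,5-dibromo-2,4,6-trimethoxyphenyl)-3-methylbutyl]-11-(triethylsilyloxy)-15-noreudesm-2-en-4-one | CC(C)C[C@H](c1c(OC)c(Br)c(OC)c(Br)c1OC)[C@@H]1C=CC(=O)[C@H]2C[C@@H](C(C)(C)O[Si](CC)(CC)CC)CC[C@]12C
F4 | step 3 | (3S)-2-(dimethoxymethyl)-3-methyl-3-(4-methylpent-3-en-1-yl)cyclohexan-1-one (C2 epimers) | COC(OC)C1C(=O)CCC[C@@]1(C)CCC=C(C)C
F5 | step 3 | 6-methoxy-15-noreudesm-11-en-4-one (C7 and C10 as in 8, C5 and C6 epimers) | C1CCC(=O)C2C(OC)[C@@H](C(C)=C)CC[C@]12C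
F6 | step 3 | 15-noreudesma-5,11-dien-4-one (C7 and C10 as in 8) | C1CCC(=O)C2=C[C@@H](C(C)=C)CC[C@]12C
F7 | step 6 | (4aR,7S,8aS)-4a-methyl-7-[2-(triethylsilyloxy)propan-2-yl]-4a,5,6,7,8,8a-hexahydronaphthalen-1-yl acetate | C1=CC=C(OC(C)=O)[C@H]2C[C@@H](C(C)(C)O[Si](CC)(CC)CC)CC[C@]12C
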